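**Retrosynthetic overview**
1. C6–prenyl is traced back to the 7-O-prenyl ether. The last step is a palladium-mediated O-to-C6 prenyl shift, so the prenyl group enters through a C–O bond.
2. O7–CH2(prenyl) is a Williamson disconnection to 5,7-dihydroxy-2',3',4'-trimethoxyisoflavone and prenyl bromide. The chelated 5-OH stays free.
3. The key disconnection is O1–C2 of ring C (together with C2–C3): phenol-O addition–elimination on an aminomethylene ketone, with C2 coming from DMF. The closure is done while ring A is still symmetric, so only one product is possible. Afterwards C6 is the only ring carbon between two free oxygens.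
4. C4–C4a comes from Friedel–Crafts acylation of phloroglucinol with (2,3,4-trimethoxyphenyl)acetic acid.
5. Ring order: rings A and B are bought; ring C is the only ring formed (step 1).

Assumption: the target has no stereocentre and no stereogenic double bond, so it is achiral and needs no enantiocontrol; (2,3,4-trimethoxyphenyl)acetic acid is taken as a catalogue chemical.

**Step 1**
Reactants: 1 phloroglucinol (benzene-1,3,5-triol); 2 (2,3,4-trimethoxyphenyl)acetic acid
Product: 5 5,7-dihydroxy-3-(2,3,4-trimethoxyphenyl)-4H-chromen-4-one, via deoxybenzoin 3 (not isolated), via enaminone 4 (not isolated)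
Conditions: BF3·OEt2 (solvent), 85 °C, 2 h; cool to 10 °C, DMF, then MeSO2Cl (3 equiv), 55 → 75 °C, 2 h; aq NaOAc work-up
Reagents that add atoms: N,N-dimethylformamide (DMF), CN(C)C=O
Why: Friedel–Crafts acylation of the threefold-symmetric, very electron-rich phloroglucinol gives the single ketone 3, its activated CH2 is aminomethylenated by the Vilsmeier-type iminium salt made from DMF and MeSO2Cl to give 4, and an ortho-OH then adds to the enamine carbon and expels Me2NH (oxa-Michael addition–elimination), the two ortho-OH groups being equivalent so that the O1–C2 bond can form in only one way.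

**Step 2**
Reactants: 5 5,7-dihydroxy-3-(2,3,4-trimethoxyphenyl)-4H-chromen-4-one; 6 prenyl bromide (1-bromo-3-methylbut-2-ene)
Product: 7 5-hydroxy-7-[(3-methylbut-2-en-1-yl)oxy]-3-(2,3,4-trimethoxyphenyl)-4H-chromen-4-one
Conditions: K2CO3 (1.2 equiv), 6 (1.05 equiv), acetone, reflux, 5 h
Reagents that add atoms: none
Why: Williamson ether synthesis in which K2CO3 ionises only the 7-OH (a vinylogous acid, pKa about 7) while the 5-OH is held in a hydrogen bond to C4=O, so SN2 attack on the primary allylic bromide gives the 7-ether alone.

**Step 3**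
Reactants: 7 5-hydroxy-7-[(3-methylbut-2-en-1-yl)oxy]-3-(2,3,4-trimethoxyphenyl)-4H-chromen-4-one
Product: 9 5,7-dihydroxy-6-(3-methylbut-2-en-1-yl)-3-(2,3,4-trimethoxyphenyl)-4H-chromen-4-one, via dienone 8 (not isolated)
Conditions: Pd(PPh3)4 (5 mol %), degassed 1,4-dioxane/t-BuOH 9:1 (0.05 M), 80 °C, Ar, 12 h
Reagents that add atoms: none
Why: Proposed new method: zerovalent palladium ionises the allylic C–O bond of 7, because the leaving 7-phenoxide is a vinylogous carboxylate (pKa about 7, comparable to 4-nitrophenoxide), to an η3-prenylpalladium cation paired with the ambident phenoxide; recombination at oxygen only regenerates 7 and stays reversible, whereas outer-sphere attack of a ring carbon on the unsubstituted CH2 terminus of the allyl unit gives dienone 8, whose tautomerisation to the phenol is irreversible, so the ether drains into the linear (not the inverted 1,1-dimethylallyl) C-prenyl isomer far below the temperature of a thermal Claisen shift; C6 is expected to win over C8 because the nucleophile is the phenoxide, for which base-mediated nuclear alkylation of 5,7-dihydroxychromones goes mainly to the carbon between the two oxygens, and because ring C was closed first, which leaves C8 next to an ether oxygen only; closest known reaction type: the palladium-catalysed O-to-C allyl shift of allyl ethers of 4-hydroxycoumarins, 4-hydroxy-2-pyranones and other enolised 1,3-dicarbonyl compounds (Tsuji–Trost manifold), not yet shown for a prenyl ether of a hydroxychromone or for site selection between two ring carbons.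

**Compound list**
1 | phloroglucinol (benzene-1,3,5-triol) | Oc1cc(O)cc(O)c1 | starting material
2 | (2,3,4-trimethoxyphenyl)acetic acid | COc1ccc(CC(=O)O)c(OC)c1OC | starting material
3 | 1-(2,4,6-trihydroxyphenyl)-2-(2,3,4-trimethoxyphenyl)ethan-1-one (deoxybenzoin) | COc1ccc(CC(=O)c2c(O)cc(O)cc2O)c(OC)c1OC | intermediate (not isolated)
4 | (E)-3-(dimethylamino)-1-(2,4,6-trihydroxyphenyl)-2-(2,3,4-trimethoxyphenyl)prop-2-en-1-one (enaminone) | COc1ccc(/C(=C\N(C)C)C(=O)c2c(O)cc(O)cc2O)c(OC)c1OC | intermediate (not isolated)
5 | 5,7-dihydroxy-3-(2,3,4-trimethoxyphenyl)-4H-chromen-4-one | COc1ccc(-c2coc3cc(O)cc(O)c3c2=O)c(OC)c1OC | intermediate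
6 | prenyl bromide (1-bromo-3-methylbut-2-ene) | CC(C)=CCBr | starting material
7 | 5-hydroxy-7-[(3-methylbut-2-en-1-yl)oxy]-3-(2,3,4-trimethoxyphenyl)-4H-chromen-4-one | COc1ccc(-c2coc3cc(OCC=C(C)C)cc(O)c3c2=O)c(OC)c1OC | intermediate
8 | 5-hydroxy-6-(3-methylbut-2-en-1-yl)-3-(2,3,4-trimethoxyphenyl)-4H-chromene-4,7(6H)-dione (dienone; racemic and transient at C6) | COc1ccc(C2=COC3=CC(=O)C(CC=C(C)C)C(O)=C3C2=O)c(OC)c1OC | intermediate (not isolated)
9 | 5,7-dihydroxy-6-(3-methylbut-2-en-1-yl)-3-(2,3,4-trimethoxyphenyl)-4H-chromen-4-one (achiral) | COc1ccc(-c2coc3cc(O)c(CC=C(C)C)c(O)c3c2=O)c(OC)c1OC | target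

**Totals**
Total step count: 3. Longest linear sequence: 3 (1 → 5 → 7 → 9). No protecting groups are used.

**Steps most likely to fail**

Step 3 (the proposed new step). The risks are attack at C8 (a C6:C8 ratio of only about 4:1 is assumed), crossover giving diprenylated material plus 5, and loss of isoprene by β-hydride elimination. The fallback uses known chemistry and fixes C6 with a halogen instead of relying on the ion pair. It sets out from 5. MOMCl and iPr2NEt in CH2Cl2 protect only the non-chelated 7-OH and give the 7-O-methoxymethyl ether F1. BnMe3N+ ICl2− with CaCO3 in CH2Cl2–MeOH iodinates ortho to the free 5-OH and gives the 6-iodide F2. Stille coupling with Bu3SnCH2CH=CMe2 and Pd(PPh3)4 in DMF at 90 °C gives the 6-prenyl MOM ether F3. Dilute HCl in MeOH at 40 °C removes the MOM group, and the sequence comes back to the route at 9.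

Step 1. The risks are Vilsmeier formylation of the electron-rich trimethoxyphenyl ring, loss of the 2'-methyl ether in hot BF3·OEt2, and incomplete acylation carried into the second stage. The fallback is stepwise and free of boron Lewis acid. It sets out from 1. A Houben–Hoesch reaction with (2,3,4-trimethoxyphenyl)acetonitrile F4 (ZnCl2, HCl gas, Et2O, 0 °C) precipitates the ketiminium chloride F5. Boiling water hydrolyses this salt to 3, which is now isolated. Me2NCH(OMe)2 in THF at 60 °C then closes ring C through 4, and the sequence comes back to the route at 5.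

Step 2. The risks are some C-alkylation of the phenoxide and a little 5,7-bis-ether. The fallback activates the alcohol instead of using a phenoxide with a halide. It sets out from 5. Mitsunobu etherification with 3-methylbut-2-en-1-ol, PPh3 and DIAD in THF at 0 °C uses only the acidic 7-OH as pronucleophile and generates no free phenoxide. It comes back to the route at 7 and makes no new compound (F0).

**Further compounds**
F1 | step 3 | 5-hydroxy-7-(methoxymethoxy)-3-(2,3,4-trimethoxyphenyl)-4H-chromen-4-one | COc1ccc(-c2coc3cc(OCOC)cc(O)c3c2=O)c(OC)c1OC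
F2 | step 3 | 5-hydroxy-6-iodo-7-(methoxymethoxy)-3-(2,3,4-trimethoxyphenyl)-4H-chromen-4-one | COc1ccc(-c2coc3cc(OCOC)c(I)c(O)c3c2=O)c(OC)c1OC
F3 | step 3 | 5-hydroxy-7-(methoxymethoxy)-6-(3-methylbut-2-en-1-yl)-3-(2,3,4-trimethoxyphenyl)-4H-chromen-4-one | COc1ccc(-c2coc3cc(OCOC)c(CC=C(C)C)c(O)c3c2=O)c(OC)c1OC
F4 | step 1 | (2,3,4-trimethoxyphenyl)acetonitrile | COc1ccc(CC#N)c(OC)c1OC
F5 | step 1 | 1-(2,4,6-trihydroxyphenyl)-2-(2,3,4-trimethoxyphenyl)ethan-1-iminium chloride | COc1ccc(CC(=[NH2+])c2c(O)cc(O)cc2O)c(OC)c1OC.[Cl-]
F0 | step 2 | none | none
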